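**Retrosynthetic overview**
- Feature: in the cyclobutane ring (C1–C4), C1/C3 carry the acyl groups and C2/C4 the 3,4-dimethoxyphenyl groups in the centrosymmetric 1α,2α,3β,4β array. Every ring bond joins an acyl-bearing to an aryl-bearing carbon, and across C1–C2 the two groups are cis, so an NH placed in that bond gives a 2,5-cis pyrrolidine with carboxylates at C2/C4 and aryls at C3/C5.
- Disconnections: both imide C(O)–N bonds (diacid chloride plus N-lithiated 5,6-dihydropyridin-2(1H)-one); the cyclobutane C1–C2 bond by loss of N2 from that pyrrolidine; the pyrrolidine C2–C3 and C4–C5 bonds by exo [3+2] cycloaddition of a glycine-imine azomethine ylide to a Z-cinnamate; the Z alkene by a Z-selective Horner–Wadsworth–Emmons reaction.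
- Ring order: pyrrolidine (step 4), contracted to the cyclobutane (step 5), the two dihydropyridinone rings attached intact last (step 8).

Key step: step 5

Remark on the chemistry: intermediates 9–12 are chiral and are formed as racemates (or in either handedness); their SMILES show one enantiomer. Cyclobutane 13 is achiral, so the sense of induction in step 4 does not matter.

**Step 1**
Reactants: 1 diphenyl phosphite; 2 tert-butyl bromoacetate
Product: 3 tert-butyl 2-(diphenoxyphosphoryl)acetate
Conditions: Et3N, CH2Cl2, 0 °C to rt
Reagents that add atoms: none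
Why: Michaelis–Becker-type P-alkylation, in which the triethylammonium salt of the phosphite attacks the primary α-bromo ester at phosphorus, is the standard way to diaryl phosphonoacetates.

**Step 2**
Reactants: 3 tert-butyl 2-(diphenoxyphosphoryl)acetate; 4 3,4-dimethoxybenzaldehyde
Product: 6 tert-butyl (Z)-3-(3,4-dimethoxyphenyl)prop-2-enoate, via sodium phosphonate carbanion 5 (not isolated)
Conditions: NaH, THF, 0 °C; then 4, −78 °C to rt; chromatography in the dark
Reagents that add atoms: none
Why: Z-selective Horner–Wadsworth–Emmons olefination, in which the electron-poor phenoxy groups on phosphorus make the oxaphosphetane collapse faster than the adducts equilibrate, so the kinetic Z alkene should predominate and the minor E isomer is removed by chromatography.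

**Step 3**
Reactants: 4 3,4-dimethoxybenzaldehyde; 7 glycine tert-butyl ester
Product: 8 tert-butyl N-[(E)-(3,4-dimethoxyphenyl)methylidene]glycinate
Conditions: MgSO4, CH2Cl2, rt; used crude
Reagents that add atoms: none
Why: Condensation of a primary amine with an aromatic aldehyde, driven by the drying agent, should give the aldimine, with the E geometry following from sterics.

**Step 4**
Reactants: 6 tert-butyl (Z)-3-(3,4-dimethoxyphenyl)prop-2-enoate; 8 tert-butyl N-[(E)-(3,4-dimethoxyphenyl)methylidene]glycinate
Product: 10 di-tert-butyl rel-(2R,3S,4S,5S)-3,5-bis(3,4-dimethoxyphenyl)pyrrolidine-2,4-dicarboxylate (2,5-cis; 3,4-cis; 2,3-trans; 4,5-trans), via copper azomethine ylide 9 (not isolated)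
Conditions: Cu(CH3CN)4PF6 (10 mol %), DTBM-SEGPHOS (11 mol %, either enantiomer or racemate), Et3N (20 mol %), THF, rt, dark
Reagents that add atoms: none
Why: In this monovalent-copper-catalysed 1,3-dipolar cycloaddition of an azomethine ylide, the N,O-chelated W-shaped ylide 9 fixes the 2,5-cis relation, suprafacial addition carries the Z geometry of 6 into the 3,4-cis relation, the ylide α-carbon attacks the β-carbon of the enoate, and the bulky bisphosphine on copper disfavours the endo approach (ester and aryl of 6 both under the metal), so the exo adduct with the 4-ester trans to the 5-aryl should form.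

**Step 5**
Reactants: 10 di-tert-butyl rel-(2R,3S,4S,5S)-3,5-bis(3,4-dimethoxyphenyl)pyrrolidine-2,4-dicarboxylate
Product: 13 di-tert-butyl (1α,2α,3β,4β)-2,4-bis(3,4-dimethoxyphenyl)cyclobutane-1,3-dicarboxylate (centrosymmetric, achiral), via 1,1-diazene 11 (not isolated), via 1,4-biradical 12 (not isolated)
Conditions: PhI(OH)OTs (2.5 equiv), NH2CO2NH4 (8 equiv), CF3CH2OH, 80 °C
Reagents that add atoms: none
Why: The trivalent iodine reagent and ammonia released from the carbamate form an iodonitrene that aminates and oxidises the free N–H of 10 to the 1,1-diazene 11, which loses N2 at 80 °C to give the singlet 1,4-biradical 12 with one radical centre α to an ester (former C2) and one benzylic (former C5). This is the known iodonitrene-mediated contraction of pyrrolidines to cyclobutanes, a variant of thermal nitrogen extrusion from 1,1-diazenes. The four-membered ring closes by direct radical–radical recombination of the 1,4-diyl, which forms the former C2–C5 bond. The two new cyclobutane stereocentres are these former C2 and C5 atoms, and they are set by memory of the pyrrolidine configuration: the singlet pair couples faster than the C2–C3 and C4–C5 bonds rotate, so the cis relation of C2-ester and C5-aryl is carried over while C3 and C4 are untouched. The step needs retention and ring closure to win over β-scission of the C3–C4 bond into two cinnamates; the singlet spin state, the captodative and benzylic stabilisation that allows N2 loss at low temperature, and the short, fully substituted tether that holds the radical ends close should secure this.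

**Step 6**
Reactants: 13 di-tert-butyl (1α,2α,3β,4β)-2,4-bis(3,4-dimethoxyphenyl)cyclobutane-1,3-dicarboxylate
Product: 14 (1α,2α,3β,4β)-2,4-bis(3,4-dimethoxyphenyl)cyclobutane-1,3-dicarboxylic acid
Conditions: CF3CO2H/CH2Cl2 (1:4), 0 °C to rt
Reagents that add atoms: none
Why: Acidolysis of the tert-butyl esters by loss of the tert-butyl cation as isobutene should give the diacid, and without base the α-stereocentres cannot epimerise.

**Step 7**
Reactants: 14 (1α,2α,3β,4β)-2,4-bis(3,4-dimethoxyphenyl)cyclobutane-1,3-dicarboxylic acid
Product: 15 (1α,2α,3β,4β)-2,4-bis(3,4-dimethoxyphenyl)cyclobutane-1,3-dicarbonyl dichloride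
Conditions: (COCl)2, DMF (cat.), CH2Cl2, 0 °C to rt; concentrate, use crude
Reagents that add atoms: oxalyl chloride, ClC(=O)C(=O)Cl
Why: Acid chloride formation through the Vilsmeier-type chloroiminium species runs under neutral to acidic conditions, which leave the ring stereocentres untouched.

**Step 8**
Reactants: 15 (1α,2α,3β,4β)-2,4-bis(3,4-dimethoxyphenyl)cyclobutane-1,3-dicarbonyl dichloride; 16 5,6-dihydropyridin-2(1H)-one
Product: 18 1,1'-[(1α,2α,3β,4β)-2,4-bis(3,4-dimethoxyphenyl)cyclobutane-1,3-dicarbonyl]bis(5,6-dihydropyridin-2(1H)-one) (CNP0199212.1), via lithium lactamate 17 (not isolated)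
Conditions: 16 (2.4 equiv), n-BuLi (2.3 equiv), THF, −78 °C; then 15, THF, −78 °C to 0 °C
Reagents that add atoms: none
Why: N-Acylation of a lactam anion by an acid chloride (imide formation) is the usual way to attach this unit, and the weakly basic N-lithio lactam 17 should attack the acyl chloride at nitrogen faster than it enolises it, so the configuration is kept.

**Compound list**
1 | diphenyl phosphite | O=[PH](Oc1ccccc1)Oc1ccccc1 | starting material
2 | tert-butyl bromoacetate | CC(C)(C)OC(=O)CBr | starting material
3 | tert-butyl 2-(diphenoxyphosphoryl)acetate | CC(C)(C)OC(=O)CP(=O)(Oc1ccccc1)Oc1ccccc1 | intermediate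
4 | 3,4-dimethoxybenzaldehyde | COc1ccc(C=O)cc1OC | starting material
5 | sodium salt of the carbanion of 3 | [Na+].CC(C)(C)OC(=O)[CH-]P(=O)(Oc1ccccc1)Oc1ccccc1 | intermediate (not isolated)
6 | tert-butyl (Z)-3-(3,4-dimethoxyphenyl)prop-2-enoate | COc1ccc(/C=C\C(=O)OC(C)(C)C)cc1OC | intermediate
7 | glycine tert-butyl ester | NCC(=O)OC(C)(C)C | starting material
8 | tert-butyl N-[(E)-(3,4-dimethoxyphenyl)methylidene]glycinate | COc1ccc(/C=N/CC(=O)OC(C)(C)C)cc1OC | intermediate
9 | copper-bound azomethine ylide of 8, drawn as the O-copper aza-dienolate, phosphine ligand omitted | COc1ccc(/C=N/C=C(\O[Cu])OC(C)(C)C)cc1OC | intermediate (not isolated)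
10 | di-tert-butyl rel-(2R,3S,4S,5S)-3,5-bis(3,4-dimethoxyphenyl)pyrrolidine-2,4-dicarboxylate | N1[C@@H](C(=O)OC(C)(C)C)[C@H](c2ccc(OC)c(OC)c2)[C@H](C(=O)OC(C)(C)C)[C@H]1c1ccc(OC)c(OC)c1 | intermediate
11 | 1,1-diazene of 10 (N-amino nitrene on the ring nitrogen, ring configuration unchanged) | [N-]=[N+]1[C@@H](C(=O)OC(C)(C)C)[C@H](c2ccc(OC)c(OC)c2)[C@H](C(=O)OC(C)(C)C)[C@H]1c1ccc(OC)c(OC)c1 | intermediate (not isolated)
12 | singlet 1,3-bis(tert-butoxycarbonyl)-2,4-bis(3,4-dimethoxyphenyl)butane-1,4-diyl, inner carbons configured as C3/C4 of 10 | CC(C)(C)OC(=O)[CH][C@H](c1ccc(OC)c(OC)c1)[C@H](C(=O)OC(C)(C)C)[CH]c1ccc(OC)c(OC)c1 | intermediate (not isolated)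
13 | di-tert-butyl (1α,2α,3β,4β)-2,4-bis(3,4-dimethoxyphenyl)cyclobutane-1,3-dicarboxylate | COc1ccc(cc1OC)[C@H]1[C@H](C(=O)OC(C)(C)C)[C@H](c2ccc(OC)c(OC)c2)[C@H]1C(=O)OC(C)(C)C | intermediate
14 | (1α,2α,3β,4β)-2,4-bis(3,4-dimethoxyphenyl)cyclobutane-1,3-dicarboxylic acid | COc1ccc(cc1OC)[C@H]1[C@H](C(=O)O)[C@H](c2ccc(OC)c(OC)c2)[C@H]1C(=O)O | intermediate
15 | (1α,2α,3β,4β)-2,4-bis(3,4-dimethoxyphenyl)cyclobutane-1,3-dicarbonyl dichloride | COc1ccc(cc1OC)[C@H]1[C@H](C(=O)Cl)[C@H](c2ccc(OC)c(OC)c2)[C@H]1C(=O)Cl | intermediate
16 | 5,6-dihydropyridin-2(1H)-one | O=C1NCCC=C1 | starting material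
17 | lithium salt of 16 (N-lithio lactam) | [Li+].O=C1[N-]CCC=C1 | intermediate (not isolated)
18 | 1,1'-[(1α,2α,3β,4β)-2,4-bis(3,4-dimethoxyphenyl)cyclobutane-1,3-dicarbonyl]bis(5,6-dihydropyridin-2(1H)-one) | COc1ccc([C@H]2[C@H](C(=O)N3CCC=CC3=O)[C@H](c3ccc(OC)c(OC)c3)[C@H]2C(=O)N2CCC=CC2=O)cc1OC | target

**Step count**
Total: 8 steps. Longest linear sequence: 7 steps (1, 2, 4, 5, 6, 7, 8); step 3 is a one-step side branch.

**Steps most likely to fail**

Step 5. The biradical may fragment by β-scission into two cinnamate molecules instead of closing. The trivalent iodine reagent may also oxidise the electron-rich dimethoxyphenyl rings in trifluoroethanol, so that little cyclobutane is recovered. The fallback sets out from 4 and returns at 14. Knoevenagel–Doebner condensation of 4 with malonic acid (pyridine, piperidine, 100 °C) passes through 2-[(3,4-dimethoxyphenyl)methylidene]propanedioic acid F1 and, after decarboxylation, should give (E)-3-(3,4-dimethoxyphenyl)prop-2-enoic acid F2. F2 is crystallised in its head-to-tail packed form and irradiated as a powder (λ > 300 nm). Topochemical [2+2] photodimerisation is expected to give the centrosymmetric diacid 14 directly, which continues with step 7. The outcome depends on obtaining the photoreactive crystal form.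

Step 4. Addition to the hindered Z-enoate may be slow, which would allow Z-to-E isomerisation or a stepwise Michael–Mannich path that scrambles the 3,4-relation, and exo over endo selectivity may be insufficient. The fallback sets out from 4 and 8 and returns at 10. Wittig olefination of 4 with Ph3P=CHCO2tBu (toluene, 80 °C) should give tert-butyl (E)-3-(3,4-dimethoxyphenyl)prop-2-enoate F3. Cycloaddition of F3 with 8 under AgOAc/PPh3/Et3N (monovalent silver, the usual endo mode) should give di-tert-butyl rel-(2R,3S,4R,5S)-3,5-bis(3,4-dimethoxyphenyl)pyrrolidine-2,4-dicarboxylate F4, the C4 epimer of 10. Equilibration of the enolisable C4 centre with DBU in toluene should give a mixture of F4 and 10. Each epimer has one cis-vicinal aryl/ester pair, so neither is expected to dominate strongly; 10 is separated and F4 is resubmitted.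

Step 8. The second acylation may stall at the mono-imide, the lactam anion may convert the acid chloride into a ketene with loss of the α-configuration, or the anion may add to the enone in conjugate fashion. The fallback sets out from 16 and returns at 18. Silylation of 16 with Me3SiCl/Et3N (CH2Cl2, rt) should give 1-(trimethylsilyl)-5,6-dihydropyridin-2(1H)-one F5. F5 is heated with diacid chloride 15 in toluene. Acyl transfer to the neutral silyl amide with loss of Me3SiCl is a known route to N-acyl lactams and needs no base.

**Further compounds**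
F1 | step 5 | 2-[(3,4-dimethoxyphenyl)methylidene]propanedioic acid | COc1ccc(C=C(C(=O)O)C(=O)O)cc1OC
F2 | step 5 | (E)-3-(3,4-dimethoxyphenyl)prop-2-enoic acid | COc1ccc(/C=C/C(=O)O)cc1OC
F3 | step 4 | tert-butyl (E)-3-(3,4-dimethoxyphenyl)prop-2-enoate | COc1ccc(/C=C/C(=O)OC(C)(C)C)cc1OC
F4 | step 4 | di-tert-butyl rel-(2R,3S,4R,5S)-3,5-bis(3,4-dimethoxyphenyl)pyrrolidine-2,4-dicarboxylate | N1[C@@H](C(=O)OC(C)(C)C)[C@H](c2ccc(OC)c(OC)c2)[C@@H](C(=O)OC(C)(C)C)[C@H]1c1ccc(OC)c(OC)c1
F5 | step 8 | 1-(trimethylsilyl)-5,6-dihydropyridin-2(1H)-one | C[Si](C)(C)N1CCC=CC1=O
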